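## Retrosynthetic overview

1. The strategy rests on the fused pair ring A (C1(Me)2–C2–C3(OH)–C4–C5(Me)–C6) and ring B (O1–C5–C6=C7–C8), which share the C5–C6 bond. A [2+2+1] cut through C5–C6, C7–C8 and C8–O1 opens both rings to a C5 methyl ketone tethered to a C6≡C7 silylalkyne, with CO as C8.
2. Polyene: the C11=C12 bond is cut (Wittig) into a ring-bearing C15 enal and a C15 phosphonium salt built from the C10 dialdehyde and a C5 phosphonate. The C8' aldehyde is carried as an ester.
3. C8–C9: the butenolide carbonyl (C8) is reduced to a lactol acetate and alkenylated under nickel catalysis with a C9–C11 alkenylboronate from 2-butyn-1-ol, which sets C8.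
4. Ynone: alkyne by ozonolysis and Ohira–Bestmann homologation of methyl 3,3-dimethylpent-4-enoate, C3 by Brown methallylboration, C5 ketone by Lemieux–Johnson cleavage.
5. Ring order: both rings form in the key step, ring A first (C5–C6), ring B second (C7–C8, then C8–O1). No other ring-forming step is needed.

Key step: step 8

Assumption: the target is taken exactly as drawn, (3R,5R,8R) in carotenoid numbering (O3 cis to O1, the C8 side chain trans to the C5 methyl), all-E. Atom labels follow carotenoid numbering, with O1 the ring oxygen and primed numbers counted from the aldehyde end.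

Remark: species that persist in the flask until a second reagent or the work-up acts on them are numbered; short-lived mechanistic species are named in the Why lines only.

## Route

Step 1
Reactants: 1 methyl 3,3-dimethylpent-4-enoate
Product: 3 methyl 3,3-dimethyl-4-oxobutanoate, via ozonide 2 (not isolated)
Conditions: O3, CH2Cl2, −78 °C; then PPh3, −78 → 20 °C
Reagents that add atoms: ozone, [O-][O+]=O
Why: Ozonolysis cleaves the only C=C bond through ozonide 2 and PPh3 reduces it to the non-enolisable neopentyl aldehyde, while the ester is untouched.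

Step 2
Reactants: 3 methyl 3,3-dimethyl-4-oxobutanoate
Product: 4 methyl 3,3-dimethylpent-4-ynoate
Conditions: dimethyl (1-diazo-2-oxopropyl)phosphonate (1.3 equiv), K2CO3 (2 equiv), MeOH, 0 → 20 °C
Reagents that add atoms: dimethyl (1-diazo-2-oxopropyl)phosphonate, COP(=O)(OC)C(=[N+]=[N-])C(C)=O
Why: Ohira–Bestmann (Seyferth–Gilbert) homologation turns the α-quaternary aldehyde into the terminal alkyne under mild carbonate conditions, which avoids the enolate cyclopropanation that a dibromide/dehydrobromination sequence would risk on this ester.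

Step 3
Reactants: 4 methyl 3,3-dimethylpent-4-ynoate
Product: 6 3,3-dimethylpent-4-ynal, via aluminium hemiacetal 5 (not isolated)
Conditions: iBu2AlH (1.05 equiv), CH2Cl2, −78 °C; aq. KNaC4H4O6; dried solution used directly (volatile aldehyde)
Reagents that add atoms: none
Why: Partial ester reduction: iBu2AlH at −78 °C stops at the tetrahedral aluminium hemiacetal 5, which gives the aldehyde only on aqueous work-up, and the terminal alkyne is inert at this temperature.

Step 4
Reactants: 6 3,3-dimethylpent-4-ynal; 7 2-methylallylmagnesium chloride (CH2=C(CH3)CH2MgCl)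
Product: 10 (4S)-2,6,6-trimethyloct-1-en-7-yn-4-ol, via B-methallyldiisopinocampheylborane 8 (not isolated), via borinate ester 9 (not isolated)
Conditions: 7 + (−)-Ipc2BOMe [from (+)-α-pinene], Et2O, −78 → 20 °C; then 6, −78 °C; then NaOH, H2O2, 0 → 20 °C
Reagents that add atoms: none
Why: Brown asymmetric methallylboration: borane 8 adds through a chair Zimmerman–Traxler transition state to one aldehyde face under reagent control and sets C3 (4S in 10, the same centre becoming 3R in the target after the priority change), and NaOH/H2O2 cleaves borinate 9.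

Step 5
Reactants: 10 (4S)-2,6,6-trimethyloct-1-en-7-yn-4-ol
Product: 11 tert-butyldimethyl{[(4S)-2,6,6-trimethyloct-1-en-7-yn-4-yl]oxy}silane
Conditions: TBSCl, imidazole, DMF, 20 °C
Reagents that add atoms: tert-butyldimethylsilyl chloride, CC(C)(C)[Si](C)(C)Cl
Why: Standard silylation of the secondary alcohol gives an ether that tolerates n-BuLi, the oxidative cleavage and the titanium step.

Step 6
Reactants: 11 tert-butyldimethyl{[(4S)-2,6,6-trimethyloct-1-en-7-yn-4-yl]oxy}silane
Product: 13 tert-butyldimethyl{[(4S)-2,6,6-trimethyl-8-(trimethylsilyl)oct-1-en-7-yn-4-yl]oxy}silane, via lithium acetylide 12 (not isolated)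
Conditions: n-BuLi (1.1 equiv), THF, −78 °C; then Me3SiCl (1.3 equiv), −78 → 0 °C
Reagents that add atoms: chlorotrimethylsilane, C[Si](C)(C)Cl
Why: The acetylenic C–H is the only acidic site, so n-BuLi gives acetylide 12 cleanly and Me3SiCl caps C7 (C-silylation of a lithium acetylide).

Step 7
Reactants: 13 tert-butyldimethyl{[(4S)-2,6,6-trimethyl-8-(trimethylsilyl)oct-1-en-7-yn-4-yl]oxy}silane
Product: 15 (4R)-4-[(tert-butyldimethylsilyl)oxy]-6,6-dimethyl-8-(trimethylsilyl)oct-7-yn-2-one, via diol 14 (not isolated)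
Conditions: OsO4 (2 mol %), NaIO4 (4 equiv), 2,6-lutidine (2 equiv), dioxane/H2O 3:1, 20 °C
Reagents that add atoms: osmium tetroxide OsO4, O=[Os](=O)(=O)=O (oxygen carrier, reoxidised by sodium periodate NaIO4, [Na+].[O-]I(=O)(=O)=O)
Why: Lemieux–Johnson oxidation (dihydroxylation, then glycol cleavage) converts the 1,1-disubstituted alkene into the C5 methyl ketone, while the hindered silylalkyne is not attacked and the lutidine buffer protects the β-silyloxy ketone.

Step 8
Reactants: 15 (4R)-4-[(tert-butyldimethylsilyl)oxy]-6,6-dimethyl-8-(trimethylsilyl)oct-7-yn-2-one; 16 carbon monoxide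
Product: 19 (6R,7aR)-6-[(tert-butyldimethylsilyl)oxy]-4,4,7a-trimethyl-3-(trimethylsilyl)-5,6,7,7a-tetrahydro-1-benzofuran-2(4H)-one, via oxatitanacyclopentene 17 (not isolated), via acyl titanacycle 18 (not isolated)
Conditions: Cp2Ti(PMe3)2 (1.1 equiv), toluene, 20 °C, argon; then CO (2 atm), 70 °C
Reagents that add atoms: none
Why: Proposed new method: divalent titanium (Cp2Ti after loss of PMe3) binds the silylalkyne and the tethered ketone and couples C5 with C6 to oxatitanacyclopentene 17 with silicon on the titanium-bound C7, CO then inserts into the Ti–C7 bond to give acyl alkoxide 18, and C8–O1 reductive elimination, pulled by capture of the titanocene fragment as Cp2Ti(CO)2, releases butenolide 19. The closest known reactions are the Cp2Ti(PMe3)2-mediated hetero-Pauson–Khand cyclocarbonylation of alkene–ketone pairs, the Ru3(CO)12- or Mo(CO)6-mediated one of alkyne–aldehyde pairs and the insertion of ketones into titanocene–silylalkyne complexes; a silylalkyne paired with a dialkyl ketone closing a six-membered ring has not been shown. Ring A is closed by the reductive C5–C6 coupling, exo at both the alkyne and the carbonyl group (6-exo-dig/6-exo-trig sense), and ring B by lactonising C–O reductive elimination that contracts the six-membered acyl titanacycle to the five-membered butenolide. The new stereocentre C5 is set under substrate control by C3: in the chair-like cyclisation O5 must stay in the plane of the forming metallacycle, which puts the C5 methyl axial, and the C3 silyloxy group then takes the equatorial site because the axial one would be syn to both axial methyl groups (at C1 and C5), so that O3 and O1 end up cis (5R). The step needs C5–C6 rather than C5–C7 coupling, which the tether length and the preference of silicon for the carbon next to titanium secure, and it needs cyclisation to outrun ketone enolisation and displacement of the substrate by CO, which the gem-dimethyl group at C1 (Thorpe–Ingold effect) and the addition of CO only after metallacycle formation are meant to secure.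

Step 9
Reactants: 19 (6R,7aR)-6-[(tert-butyldimethylsilyl)oxy]-4,4,7a-trimethyl-3-(trimethylsilyl)-5,6,7,7a-tetrahydro-1-benzofuran-2(4H)-one
Product: 20 (6R,7aR)-6-hydroxy-4,4,7a-trimethyl-5,6,7,7a-tetrahydro-1-benzofuran-2(4H)-one
Conditions: Bu4NF·3H2O (3 equiv), THF, 0 → 20 °C
Reagents that add atoms: none
Why: Fluoride cleaves the O3 silyl ether and protodesilylates the C7–Si bond, which is activated by the adjacent lactone carbonyl, so no selectivity between the two silicon groups is needed; the product has the constitution and relative configuration of epi-loliolide, which serves as a check on the C3/C5 relation.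

Step 10
Reactants: 20 (6R,7aR)-6-hydroxy-4,4,7a-trimethyl-5,6,7,7a-tetrahydro-1-benzofuran-2(4H)-one
Product: 22 (6R,7aR)-2-acetoxy-4,4,7a-trimethyl-2,4,5,6,7,7a-hexahydro-1-benzofuran-6-yl acetate (C8 epimers), via bis(aluminium alkoxide) 21 (not isolated)
Conditions: iBu2AlH (2.3 equiv), CH2Cl2, −78 °C; then pyridine, DMAP, Ac2O, −78 → 20 °C
Reagents that add atoms: acetic anhydride, CC(=O)OC(C)=O
Why: Reductive acetylation: iBu2AlH reduces the butenolide carbonyl 1,2 to the aluminium lactolate (C6 is fully substituted, so conjugate reduction is disfavoured) and Ac2O/pyridine/DMAP acetylates both aluminium alkoxides in situ, while the quaternary C5 rules out aromatisation to a furan.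

Step 11
Reactants: 23 2-butyn-1-ol
Product: 24 (but-2-yn-1-yloxy)(tert-butyl)dimethylsilane
Conditions: TBSCl, imidazole, CH2Cl2, 0 → 20 °C
Reagents that add atoms: tert-butyldimethylsilyl chloride, CC(C)(C)[Si](C)(C)Cl
Why: Routine silylation of the primary alcohol.

Step 12
Reactants: 24 (but-2-yn-1-yloxy)(tert-butyl)dimethylsilane
Product: 25 tert-butyldimethyl{[(2Z)-3-(4,4,5,5-tetramethyl-1,3,2-dioxaborolan-2-yl)but-2-en-1-yl]oxy}silane
Conditions: B2pin2 (1.1 equiv), CuCl (5 mol %), PCy3 (6 mol %), NaOtBu (10 mol %), MeOH (2 equiv), toluene, 20 °C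
Reagents that add atoms: bis(pinacolato)diboron, CC1(C)OB(OC1(C)C)B1OC(C)(C)C(C)(C)O1
Why: Cu-catalysed formal hydroboration: the Cu–Bpin species adds syn across the alkyne with boron at the carbon remote from the propargylic oxygen and methanol protonates the C–Cu bond with retention, which places boron trans to CH2O (the later C8/C11 trans relation).

Step 13
Reactants: 22 (6R,7aR)-2-acetoxy-4,4,7a-trimethyl-2,4,5,6,7,7a-hexahydro-1-benzofuran-6-yl acetate (C8 epimers); 25 tert-butyldimethyl{[(2Z)-3-(4,4,5,5-tetramethyl-1,3,2-dioxaborolan-2-yl)but-2-en-1-yl]oxy}silane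
Product: 26 (2R,6R,7aR)-2-[(2E)-4-[(tert-butyldimethylsilyl)oxy]but-2-en-2-yl]-4,4,7a-trimethyl-2,4,5,6,7,7a-hexahydro-1-benzofuran-6-yl acetate
Conditions: Ni(cod)2 (10 mol %), TADDOL-derived P-phenyl phosphonite (12 mol %, matched antipode), 25 (1.5 equiv), K3PO4 (2 equiv), H2O (5 equiv), THF, 0 → 20 °C
Reagents that add atoms: none
Why: Proposed new method: zerovalent nickel from Ni(cod)2 ionises the allylic acetal C8–OAc bond of either epimer of 22 to one nickel-bound 2-oxa-allyl (oxocarbenium) species, the alkenyl group is transferred from boron with phosphate assistance and C–C reductive elimination occurs at the oxygen-bearing, less hindered terminus C8 rather than at the fully substituted C6, with retention of the alkene geometry; the face is chosen by the chiral phosphonite (catalyst control, new stereocentre C8 = R), used as the antipode that reinforces the small inherent preference for entry anti to the axial C5 methyl; the closest known reactions are the Ni-catalysed coupling of boronic acids with 2H-chromene acetals and the Ni-catalysed allylic alkenylation of allylic acetates with alkenylborates, neither shown on a 2-acyloxy-2,5-dihydrofuran.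

Step 14
Reactants: 26 (2R,6R,7aR)-2-[(2E)-4-[(tert-butyldimethylsilyl)oxy]but-2-en-2-yl]-4,4,7a-trimethyl-2,4,5,6,7,7a-hexahydro-1-benzofuran-6-yl acetate
Product: 27 (2R,6R,7aR)-2-[(2E)-4-hydroxybut-2-en-2-yl]-4,4,7a-trimethyl-2,4,5,6,7,7a-hexahydro-1-benzofuran-6-yl acetate
Conditions: Bu4NF (1.2 equiv), AcOH (1.2 equiv), THF, 0 °C
Reagents that add atoms: none
Why: Buffered fluoride removes the primary allylic silyl ether, while the secondary acetate and the acid-sensitive doubly allylic C8–O1 bond are left alone under these near-neutral conditions.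

Step 15
Reactants: 27 (2R,6R,7aR)-2-[(2E)-4-hydroxybut-2-en-2-yl]-4,4,7a-trimethyl-2,4,5,6,7,7a-hexahydro-1-benzofuran-6-yl acetate
Product: 28 (2R,6R,7aR)-4,4,7a-trimethyl-2-[(2E)-4-oxobut-2-en-2-yl]-2,4,5,6,7,7a-hexahydro-1-benzofuran-6-yl acetate
Conditions: activated MnO2 (20 equiv), CH2Cl2, 20 °C
Reagents that add atoms: none
Why: MnO2 oxidises only the allylic primary alcohol to the enal under neutral conditions, which protects the γ-stereocentre C8 from epimerisation.

Step 16
Reactants: 29 diethyl (2-oxoethyl)phosphonate; 30 ethyl 2-(triphenylphosphoranylidene)propanoate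
Product: 31 ethyl (2E)-4-(diethoxyphosphoryl)-2-methylbut-2-enoate
Conditions: CH2Cl2, 20 °C
Reagents that add atoms: none
Why: Wittig reaction of a stabilised ylide with the aldehyde gives the (E)-trisubstituted enoate selectively.

Step 17
Reactants: 31 ethyl (2E)-4-(diethoxyphosphoryl)-2-methylbut-2-enoate; 32 (2E,4E,6E)-2,7-dimethylocta-2,4,6-trienedial
Product: 34 ethyl (2E,4E,6E,8E,10E)-2,6,11-trimethyl-12-oxododeca-2,4,6,8,10-pentaenoate, via phosphonate carbanion sodium salt 33 (not isolated)
Conditions: NaH (1.0 equiv), THF, 0 °C; then added to 32 (2.5 equiv), THF, −20 → 20 °C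
Reagents that add atoms: none
Why: Horner–Wadsworth–Emmons reaction at the carbon next to phosphorus forms C11'=C12' E-selectively, and the excess of the symmetric dialdehyde together with the lower electrophilicity of the longer product aldehyde favours mono-olefination.

Step 18
Reactants: 34 ethyl (2E,4E,6E,8E,10E)-2,6,11-trimethyl-12-oxododeca-2,4,6,8,10-pentaenoate
Product: 35 ethyl (2E,4E,6E,8E,10E)-12-hydroxy-2,6,11-trimethyldodeca-2,4,6,8,10-pentaenoate
Conditions: NaBH4, EtOH/CH2Cl2, −20 °C
Reagents that add atoms: none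
Why: NaBH4 reduces the conjugated aldehyde 1,2 and leaves the ester.

Step 19
Reactants: 35 ethyl (2E,4E,6E,8E,10E)-12-hydroxy-2,6,11-trimethyldodeca-2,4,6,8,10-pentaenoate
Product: 36 [(2E,4E,6E,8E,10E)-12-ethoxy-2,7,11-trimethyl-12-oxododeca-2,4,6,8,10-pentaen-1-yl]triphenylphosphonium bromide
Conditions: PPh3·HBr (1.05 equiv), CH2Cl2/EtOH, 0 → 20 °C, dark
Reagents that add atoms: triphenylphosphine hydrobromide, [Br-].[PH+](c1ccccc1)(c1ccccc1)c1ccccc1
Why: Polyenylic alcohols are converted by PPh3·HBr through the delocalised allylic cation into the terminal phosphonium salt, the standard way to carotenoid Wittig salts.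

Step 20
Reactants: 28 (2R,6R,7aR)-4,4,7a-trimethyl-2-[(2E)-4-oxobut-2-en-2-yl]-2,4,5,6,7,7a-hexahydro-1-benzofuran-6-yl acetate; 36 [(2E,4E,6E,8E,10E)-12-ethoxy-2,7,11-trimethyl-12-oxododeca-2,4,6,8,10-pentaen-1-yl]triphenylphosphonium bromide
Product: 38 ethyl (2E,4E,6E,8E,10E,12E,14E)-15-[(2R,6R,7aR)-6-acetoxy-4,4,7a-trimethyl-2,4,5,6,7,7a-hexahydro-1-benzofuran-2-yl]-2,6,11-trimethylhexadeca-2,4,6,8,10,12,14-heptaenoate, via ylide 37 (not isolated)
Conditions: 1,2-epoxybutane (10 equiv), EtOH, 70 °C, argon, dark; then heptane, 80 °C (Z → E equilibration)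
Reagents that add atoms: none
Why: Wittig olefination under the neutral epoxide protocol: 1,2-epoxybutane takes up HBr, the highly stabilised ylide 37 adds to enal 28 without exposing the γ-stereocentre C8 to free strong base, and heat should equilibrate the hindered 11Z isomer to all-E.

Step 21
Reactants: 38 ethyl (2E,4E,6E,8E,10E,12E,14E)-15-[(2R,6R,7aR)-6-acetoxy-4,4,7a-trimethyl-2,4,5,6,7,7a-hexahydro-1-benzofuran-2-yl]-2,6,11-trimethylhexadeca-2,4,6,8,10,12,14-heptaenoate
Product: 39 (2R,6R,7aR)-2-[(2E,4E,6E,8E,10E,12E,14E)-16-hydroxy-6,11,15-trimethylhexadeca-2,4,6,8,10,12,14-heptaen-2-yl]-4,4,7a-trimethyl-2,4,5,6,7,7a-hexahydro-1-benzofuran-6-ol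
Conditions: iBu2AlH (5 equiv), CH2Cl2, −78 → −40 °C; aq. KNaC4H4O6
Reagents that add atoms: none
Why: Excess iBu2AlH reduces the conjugated ester 1,2 to the C8' allylic alcohol and cleaves the 3-acetate in the same operation.

Step 22
Reactants: 39 (2R,6R,7aR)-2-[(2E,4E,6E,8E,10E,12E,14E)-16-hydroxy-6,11,15-trimethylhexadeca-2,4,6,8,10,12,14-heptaen-2-yl]-4,4,7a-trimethyl-2,4,5,6,7,7a-hexahydro-1-benzofuran-6-ol
Product: 40 (2E,4E,6E,8E,10E,12E,14E)-15-[(2R,6R,7aR)-6-hydroxy-4,4,7a-trimethyl-2,4,5,6,7,7a-hexahydro-1-benzofuran-2-yl]-2,6,11-trimethylhexadeca-2,4,6,8,10,12,14-heptaenal (CNP0118413.1)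
Conditions: activated MnO2 (20 equiv), CH2Cl2, 20 °C, dark
Reagents that add atoms: none
Why: MnO2 oxidises the polyenylic primary alcohol selectively to the aldehyde and leaves the saturated secondary C3 alcohol, so the target needs no final deprotection.

## Compound list

1 | methyl 3,3-dimethylpent-4-enoate | COC(=O)CC(C)(C)C=C | starting material
2 | methyl 3-methyl-3-(1,2,4-trioxolan-3-yl)butanoate (ozonide) | COC(=O)CC(C)(C)C1OCOO1 | intermediate
3 | methyl 3,3-dimethyl-4-oxobutanoate | COC(=O)CC(C)(C)C=O | intermediate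
4 | methyl 3,3-dimethylpent-4-ynoate | COC(=O)CC(C)(C)C#C | intermediate
5 | diisobutylaluminium hemiacetal of 4 | COC(CC(C)(C)C#C)O[Al](CC(C)C)CC(C)C | intermediate
6 | 3,3-dimethylpent-4-ynal | C#CC(C)(C)CC=O | intermediate
7 | 2-methylallylmagnesium chloride | CC(=C)C[Mg]Cl | starting material
8 | B-(2-methylallyl)diisopinocampheylborane, (+)-α-pinene series | CC(=C)CB([C@@H]1C[C@@H]2C[C@H]([C@H]1C)C2(C)C)[C@@H]1C[C@@H]2C[C@H]([C@H]1C)C2(C)C | intermediate
9 | diisopinocampheylborinate ester of 10 | C#CC(C)(C)C[C@@H](OB([C@@H]1C[C@@H]2C[C@H]([C@H]1C)C2(C)C)[C@@H]1C[C@@H]2C[C@H]([C@H]1C)C2(C)C)CC(C)=C | intermediate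
10 | (4S)-2,6,6-trimethyloct-1-en-7-yn-4-ol | C#CC(C)(C)C[C@@H](O)CC(C)=C | intermediate
11 | tert-butyldimethyl{[(4S)-2,6,6-trimethyloct-1-en-7-yn-4-yl]oxy}silane | C#CC(C)(C)C[C@@H](O[Si](C)(C)C(C)(C)C)CC(C)=C | intermediate
12 | lithium acetylide of 11 | [Li]C#CC(C)(C)C[C@@H](O[Si](C)(C)C(C)(C)C)CC(C)=C | intermediate
13 | tert-butyldimethyl{[(4S)-2,6,6-trimethyl-8-(trimethylsilyl)oct-1-en-7-yn-4-yl]oxy}silane | C[Si](C)(C)C#CC(C)(C)C[C@@H](O[Si](C)(C)C(C)(C)C)CC(C)=C | intermediate
14 | (4R)-4-[(tert-butyldimethylsilyl)oxy]-2,6,6-trimethyl-8-(trimethylsilyl)oct-7-yne-1,2-diol (C2 epimers) | C[Si](C)(C)C#CC(C)(C)C[C@@H](O[Si](C)(C)C(C)(C)C)CC(C)(O)CO | intermediate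
15 | (4R)-4-[(tert-butyldimethylsilyl)oxy]-6,6-dimethyl-8-(trimethylsilyl)oct-7-yn-2-one | C[Si](C)(C)C#CC(C)(C)C[C@@H](O[Si](C)(C)C(C)(C)C)CC(C)=O | intermediate
16 | carbon monoxide | [C-]#[O+] | starting material
17 | bis(cyclopentadienyl) oxatitanacyclopentene from 15 (Cp written as σ-C5H5 in the line notation) | C[Si](C)(C)C1=C2C(C)(C)C[C@@H](O[Si](C)(C)C(C)(C)C)C[C@@]2(C)O[Ti]1(C3C=CC=C3)C4C=CC=C4 | intermediate
18 | bis(cyclopentadienyl) acyl oxatitanacycle after CO insertion (Cp written as σ-C5H5) | C[Si](C)(C)C1=C2C(C)(C)C[C@@H](O[Si](C)(C)C(C)(C)C)C[C@@]2(C)O[Ti](C3C=CC=C3)(C4C=CC=C4)C1=O | intermediate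
19 | (6R,7aR)-6-[(tert-butyldimethylsilyl)oxy]-4,4,7a-trimethyl-3-(trimethylsilyl)-5,6,7,7a-tetrahydro-1-benzofuran-2(4H)-one | C[Si](C)(C)C1=C2C(C)(C)C[C@@H](O[Si](C)(C)C(C)(C)C)C[C@@]2(C)OC1=O | intermediate
20 | (6R,7aR)-6-hydroxy-4,4,7a-trimethyl-5,6,7,7a-tetrahydro-1-benzofuran-2(4H)-one | O=C1C=C2C(C)(C)C[C@@H](O)C[C@@]2(C)O1 | intermediate
21 | bis(diisobutylaluminium) alkoxide of the lactol from 20 (C8 epimers) | CC(C)C[Al](CC(C)C)OC1C=C2C(C)(C)C[C@@H](O[Al](CC(C)C)CC(C)C)C[C@@]2(C)O1 | intermediate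
22 | (6R,7aR)-2-acetoxy-4,4,7a-trimethyl-2,4,5,6,7,7a-hexahydro-1-benzofuran-6-yl acetate (C8 epimers) | CC(=O)OC1C=C2C(C)(C)C[C@@H](OC(C)=O)C[C@@]2(C)O1 | intermediate
23 | 2-butyn-1-ol | CC#CCO | starting material
24 | (but-2-yn-1-yloxy)(tert-butyl)dimethylsilane | CC#CCO[Si](C)(C)C(C)(C)C | intermediate
25 | tert-butyldimethyl{[(2Z)-3-(4,4,5,5-tetramethyl-1,3,2-dioxaborolan-2-yl)but-2-en-1-yl]oxy}silane | CC(C)(C)[Si](C)(C)OC/C=C(\C)B1OC(C)(C)C(C)(C)O1 | intermediate
26 | (2R,6R,7aR)-2-[(2E)-4-[(tert-butyldimethylsilyl)oxy]but-2-en-2-yl]-4,4,7a-trimethyl-2,4,5,6,7,7a-hexahydro-1-benzofuran-6-yl acetate | CC(C)(C)[Si](C)(C)OC/C=C(\C)[C@H]1C=C2C(C)(C)C[C@@H](OC(C)=O)C[C@@]2(C)O1 | intermediate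
27 | (2R,6R,7aR)-2-[(2E)-4-hydroxybut-2-en-2-yl]-4,4,7a-trimethyl-2,4,5,6,7,7a-hexahydro-1-benzofuran-6-yl acetate | OC/C=C(\C)[C@H]1C=C2C(C)(C)C[C@@H](OC(C)=O)C[C@@]2(C)O1 | intermediate
28 | (2R,6R,7aR)-4,4,7a-trimethyl-2-[(2E)-4-oxobut-2-en-2-yl]-2,4,5,6,7,7a-hexahydro-1-benzofuran-6-yl acetate | O=C/C=C(\C)[C@H]1C=C2C(C)(C)C[C@@H](OC(C)=O)C[C@@]2(C)O1 | intermediate
29 | diethyl (2-oxoethyl)phosphonate | CCOP(=O)(CC=O)OCC | starting material
30 | ethyl 2-(triphenylphosphoranylidene)propanoate | CCOC(=O)C(C)=P(c1ccccc1)(c1ccccc1)c1ccccc1 | starting material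
31 | ethyl (2E)-4-(diethoxyphosphoryl)-2-methylbut-2-enoate | CCOC(=O)/C(C)=C/CP(=O)(OCC)OCC | intermediate
32 | (2E,4E,6E)-2,7-dimethylocta-2,4,6-trienedial | O=C/C(C)=C/C=C/C=C(\C)C=O | starting material
33 | sodium salt of the carbanion of 31 | [Na+].CCOC(=O)/C(C)=C/[CH-]P(=O)(OCC)OCC | intermediate
34 | ethyl (2E,4E,6E,8E,10E)-2,6,11-trimethyl-12-oxododeca-2,4,6,8,10-pentaenoate | C\C(C(=O)OCC)=C/C=C/C(C)=C/C=C/C=C(C)/C=O | intermediate
35 | ethyl (2E,4E,6E,8E,10E)-12-hydroxy-2,6,11-trimethyldodeca-2,4,6,8,10-pentaenoate | C\C(C(=O)OCC)=C/C=C/C(C)=C/C=C/C=C(C)/CO | intermediate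
36 | [(2E,4E,6E,8E,10E)-12-ethoxy-2,7,11-trimethyl-12-oxododeca-2,4,6,8,10-pentaen-1-yl]triphenylphosphonium bromide | C\C(C(=O)OCC)=C/C=C/C(C)=C/C=C/C=C(C)/C[P+](c1ccccc1)(c1ccccc1)c1ccccc1.[Br-] | intermediate
37 | ethyl (2E,4E,6E,8E,10E)-2,6,11-trimethyl-12-(triphenyl-λ5-phosphanylidene)dodeca-2,4,6,8,10-pentaenoate (ylide) | C\C(C(=O)OCC)=C/C=C/C(C)=C/C=C/C=C(C)/C=P(c1ccccc1)(c1ccccc1)c1ccccc1 | intermediate
38 | ethyl (2E,4E,6E,8E,10E,12E,14E)-15-[(2R,6R,7aR)-6-acetoxy-4,4,7a-trimethyl-2,4,5,6,7,7a-hexahydro-1-benzofuran-2-yl]-2,6,11-trimethylhexadeca-2,4,6,8,10,12,14-heptaenoate | C\C(C(=O)OCC)=C/C=C/C(C)=C/C=C/C=C(C)/C=C/C=C(\C)[C@H]1C=C2C(C)(C)C[C@@H](OC(C)=O)C[C@@]2(C)O1 | intermediate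
39 | (2R,6R,7aR)-2-[(2E,4E,6E,8E,10E,12E,14E)-16-hydroxy-6,11,15-trimethylhexadeca-2,4,6,8,10,12,14-heptaen-2-yl]-4,4,7a-trimethyl-2,4,5,6,7,7a-hexahydro-1-benzofuran-6-ol | C\C(CO)=C/C=C/C(C)=C/C=C/C=C(C)/C=C/C=C(\C)[C@H]1C=C2C(C)(C)C[C@@H](O)C[C@@]2(C)O1 | intermediate
40 | (2E,4E,6E,8E,10E,12E,14E)-15-[(2R,6R,7aR)-6-hydroxy-4,4,7a-trimethyl-2,4,5,6,7,7a-hexahydro-1-benzofuran-2-yl]-2,6,11-trimethylhexadeca-2,4,6,8,10,12,14-heptaenal | C\C(C=O)=C/C=C/C(C)=C/C=C/C=C(C)/C=C/C=C(\C)[C@H]1C=C2C(C)(C)C[C@@H](O)C[C@@]2(C)O1 | target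

## Step count and risks

Total step count: 22. Longest linear sequence: 16 steps (1–10, 13–15, 20–22); steps 11–12 and 16–19 are side branches.

Steps most likely to fail:

**Step 8 (proposed new method).** The oxidative coupling of the hindered methyl ketone with the silylalkyne may stall, CO may displace the organic ligands from titanium before insertion, or the acyl alkoxide may resist C–O reductive elimination because of the strong Ti–O bond. The facial selectivity at C5 may also erode if the cyclisation leaves the chair. The fallback separates the C–C coupling from the carbonylation and uses known reactions. It sets out from ynone 15: Cp2Ti(PMe3)2 (toluene, 20 °C) gives titanacycle 17 as before, but CO is withheld and the Ti–C7 bond is cleaved with I2, followed by aqueous work-up. This should give (1R,2Z,5R)-5-[(tert-butyldimethylsilyl)oxy]-2-[iodo(trimethylsilyl)methylidene]-1,3,3-trimethylcyclohexan-1-ol F1, with iodine cis to the tertiary hydroxyl. Pd(PPh3)4-catalysed carbonylative lactonisation of this (Z)-γ-hydroxy alkenyl iodide (CO 1 atm, Et3N, MeCN, 60 °C) then closes ring B, and the route is rejoined at butenolide 19.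

**Step 13 (proposed new method).** Ionisation of the acetal acetate by nickel may be slow, alkenyl transfer from the pinacol boronate may lag behind hydrolysis of the acetate, and the face selectivity at C8 may be poor because the C5 methyl and C4 flank the two faces almost equally. The fallback is the known metal-free alkenyl transfer from a trifluoroborate to an oxocarbenium ion, and it sets out from diacetate 22 and boronate 25. KHF2 (aqueous MeOH, 0 °C) converts 25 into potassium {(2Z)-4-[(tert-butyldimethylsilyl)oxy]but-2-en-2-yl}trifluoroborate F2. BF3·OEt2 (MeCN/CH2Cl2, −40 °C) ionises 22 to the cyclic oxocarbenium ion, to which F2 adds at C8. Face selection is then left to the substrate, so the C8 epimer (2S,6R,7aR)-2-[(2E)-4-[(tert-butyldimethylsilyl)oxy]but-2-en-2-yl]-4,4,7a-trimethyl-2,4,5,6,7,7a-hexahydro-1-benzofuran-6-yl acetate F3 is expected beside the desired isomer and is removed by chromatography. The route is rejoined at 26.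

**Step 20.** The Wittig union may give E/Z scrambling at C11=C12 that does not fully equilibrate, and prolonged heating may epimerise C8 through γ-deprotonation of enal 28. The fallback replaces the thermal Wittig by a low-temperature Horner–Wadsworth–Emmons union and sets out from hydroxy ester 35. PBr3 (Et2O, −20 °C) gives ethyl (2E,4E,6E,8E,10E)-12-bromo-2,6,11-trimethyldodeca-2,4,6,8,10-pentaenoate F4, which is used at once. Arbuzov reaction with P(OEt)3 gives ethyl (2E,4E,6E,8E,10E)-12-(diethoxyphosphoryl)-2,6,11-trimethyldodeca-2,4,6,8,10-pentaenoate F5. Its anion, pre-formed with LiN(SiMe3)2 (THF, −78 °C), is treated with 28 at −78 °C, which should form C11=C12 E-selectively without heat or free base. The route is rejoined at ester 38.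

## Further compounds

F1 | step 8 | (1R,2Z,5R)-5-[(tert-butyldimethylsilyl)oxy]-2-[iodo(trimethylsilyl)methylidene]-1,3,3-trimethylcyclohexan-1-ol | C[Si](C)(C)/C(I)=C1\C(C)(C)C[C@@H](O[Si](C)(C)C(C)(C)C)C[C@@]1(C)O
F2 | step 13 | potassium {(2Z)-4-[(tert-butyldimethylsilyl)oxy]but-2-en-2-yl}trifluoroborate | [K+].CC(C)(C)[Si](C)(C)OC/C=C(\C)[B-](F)(F)F
F3 | step 13 | (2S,6R,7aR)-2-[(2E)-4-[(tert-butyldimethylsilyl)oxy]but-2-en-2-yl]-4,4,7a-trimethyl-2,4,5,6,7,7a-hexahydro-1-benzofuran-6-yl acetate | CC(C)(C)[Si](C)(C)OC/C=C(\C)[C@@H]1C=C2C(C)(C)C[C@@H](OC(C)=O)C[C@@]2(C)O1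
F4 | step 20 | ethyl (2E,4E,6E,8E,10E)-12-bromo-2,6,11-trimethyldodeca-2,4,6,8,10-pentaenoate | C\C(C(=O)OCC)=C/C=C/C(C)=C/C=C/C=C(C)/CBr
F5 | step 20 | ethyl (2E,4E,6E,8E,10E)-12-(diethoxyphosphoryl)-2,6,11-trimethyldodeca-2,4,6,8,10-pentaenoate | C\C(C(=O)OCC)=C/C=C/C(C)=C/C=C/C=C(C)/CP(=O)(OCC)OCC
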